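## The problem

The target is an isoflavan: ring A is fused to the saturated oxygen ring C, ring B hangs on C3, and ring B is fused at C2'–C3' to a 2,2-dimethyl-2H-pyran whose oxygen sits on C2', with a free hydroxyl on C4'. C3 is the only stereocentre (R, read from the SMILES). Nothing in the molecule can relay to it, so it has to be set absolutely, and because it is benzylic to ring B it epimerises easily whenever it is alpha to a carbonyl group. Ring A is a fully differentiated phloroglucinol: O1 is the ring ether, O5 a methyl ether, O7 a free phenol, the prenyl group sits on C6 between the two exocyclic oxygens, and C8 is unsubstituted. Prenylation and O-alkylation of a preformed phloroglucinol do not tell C6 from C8 or O5 from O7 reliably. The prenyl alkene, the chromene double bond and the electron-rich phenols exclude hydrogenolysis, strong acid (an ortho-prenylphenol cyclises to a chroman) and oxidants late in the route. On ring B, the oxygen that must enter the pyran (O2') is the more hindered of two otherwise similar phenols. The feature that opens a de novo route is the sequence C5(O)–C6(prenyl)–C7(O)–C8(H)–C8a(O1)–C4a. It maps onto ketene carbon, alkyl-bearing carbon of an ynol ether, oxygen-bearing carbon of the ynol ether, ketene alpha-carbon and the two carbons of a ring C enol ether, so ring A can be grown on ring C with every substituent placed by the reaction itself.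

## Retrosynthesis

**Pyran ring of ring B (39 ⇒ 38 ⇒ 34).** The last operation is fluoride removal of two aryl silyl ethers from 38. The chromene of 38 is cut at the bond from C3' to its vinylic carbon and traced to the 1,1-dimethylpropargyl aryl ether 34. Condensation of a free resorcinol with an enal could close onto O2' or O4' and onto C3' or C5'. The propargyl ether rearrangement from O2' can only reach C3', because C1' is substituted. The forward step needs heat only, which the silyl ethers, the prenyl group and the methyl ether tolerate.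

**Methyl ether (34 ⇒ 33).** The O5–CH3 bond is cut. Phenol 33 has a single free hydroxyl, so no selectivity is asked of the methylation. It is placed before the thermal step so that no free ortho-prenylphenol is heated.

**Ring A (33 ⇒ 23 + 28).** Four bonds are cut: C8–C8a, C5–C6, C7–C8 and C4a–C5. The precursors are the dihydropyranyl diazomethyl ketone 23 and the siloxyalkyne 28. Against cuts that keep ring A intact (C-ring closures onto a preformed phloroglucinol), this one fixes the 5-O/6-prenyl/7-O pattern by the polarity of a ketene and an ynol ether. It also delivers O5 free and O7 silylated, which is exactly the differentiation needed. The forward reaction has to generate a vinylketene under conditions that spare an aryl propargyl ether and a trisubstituted alkene.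

**Siloxyalkyne (28 ⇒ 25 ⇒ 24).** The C–C triple bond is traced to the ester carbonyl of 25 plus one carbon from dibromomethane (ynolate formation, O-silylation). Ester 25 comes from commercial acid 24. This places the prenyl group without any allylation chemistry.

**Diazo ketone and the ring B ethers (23 ⇒ 20 ⇒ 18 + 19; 18 ⇒ 17 ⇒ 16).** The diazo group is traced to the methyl ketone 20 by diazo transfer, because acid chloride and diazomethane routes fail with unsaturated acyl groups. The O2'–C bond is cut to phenol 18 and the propargylic chloride 19. A tertiary propargyl ether with a free acetylenic C–H would not survive the titanium Lewis acid and the amide bases of the earlier steps. Both phenols therefore travel as triisopropylsilyl ethers as far as 16 and are differentiated late, 16 ⇒ 17 ⇒ 18. The forward mono-silylation of 17 relies on the O2' hydroxyl being flanked by the dihydropyranyl substituent.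

**Acetyl group on ring C (16 ⇒ 13 + 14 ⇒ 11).** The bond between the enol ether carbon and the acetyl carbon is cut to the ketene acetal phosphate 13 and the acetyl anion equivalent 14. Phosphate 13 comes from lactone 11 by enolate O-phosphorylation. The acetyl group is only a carrier: this bond is broken again in the Wolff shift. The precursor 11 is a simple 5-aryl-delta-valerolactone with the stereocentre beta to oxygen and not enolisable.

**Stereocentre (11 ⇒ 9 ⇒ 6 + 7).** The lactone C–O bond and the bond that becomes C3–C4 are cut. This leads to the arylacetyl imide 6 and tert-butyl acrylate 7, joined by an auxiliary-controlled Michael addition. A catalytic conjugate arylation of an unsaturated lactone would place the aryl group on the wrong carbon. The forward sequence asks for high facial selectivity and prompt reductive removal of the auxiliary, after which the centre is configurationally safe.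

**Imide (6 ⇒ 3 + 4; 3 ⇒ 1).** The N-acyl bond is cut to acid 3 and the (R)-oxazolidinone 4. Acid 3 is the bis-silyl ether of commercial 2,4-dihydroxyphenylacetic acid 1.

## Roads not taken

**Alternative 1:** Ring C is cut at C3–C4 and O1–C2. A chiral triazolylidene carbene converts the activated ring B arylacetic ester A3 into an azolium enolate, which adds to the ring A ortho-quinone methide A2 (released from a benzylic sulfone) and lactonises to the chroman-2-one A1.
- Merits: the two aromatic rings are joined convergently, enantiocontrol is catalytic, and the chromene of ring B is in place from the start.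
- Weak points:
  - A2 carries OMe, prenyl and protected OH in a 1,2,3-array next to the methide carbon. It must be made from a phloroglucinol by the regioselective prenylation and O-differentiation that are the central difficulty of ring A.
  - The two donor oxygens also make this quinone methide a poor electrophile, and the methide carbon is flanked by OMe.
  - In A1 the stereocentre is both benzylic and alpha to an aryl ester carbonyl, under basic carbene conditions, so erosion of configuration is a real threat.
  - C2 arrives as a carbonyl and needs reduction to the diol and re-closure (two or three steps), since silane/acid deoxygenation is incompatible with prenyl, chromene and acetal groups.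
- Comparison: this road is more convergent and uses no stoichiometric auxiliary, and it would be shorter on the longest line. The chosen plan sets against this regiochemical certainty in ring A, C2 at the right oxidation level throughout, and a stereocentre that is alpha to a carbonyl for one step only.

**Alternative 2:** Ring B is cut at C1'–C6' and C3'–C4'. KOt-Bu promotes Michael addition of the chroman-3-ylacetone A5, through its more substituted enolate, to methyl acrylate and Claisen closure to the cyclohexane-1,3-dione A4, which is aromatised later.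
- Merits: the annulation is thermal, cheap and scalable, and C3 carries only alkyl groups and is robust until the end.
- Weak points:
  - The methyl enolate of A5 competes with the required internal one.
  - Dehydrogenation of A4 to a resorcinol (halogenation–elimination, Pd/C at high temperature or quinone oxidants) threatens the prenyl alkene, the electron-rich ring A and the benzylic C4.
  - The resulting free resorcinol must then close the pyran onto O2'/C3' against O4'/C3' and O4'/C5', with no handle to direct it.
  - Ring A and the stereocentre of A5 must be made beforehand by separate chemistry, so the key step solves neither main problem of the target.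
- Comparison: this road is equal or better in simplicity and scalability of its ring-forming step, with no photochemistry. The chosen plan sets against this that its key step builds the hardest ring with full regiocontrol and exposes the sensitive alkenes to no oxidant.

**Alternative 3:** Ring C is cut at C4–C4a and O1–C2. The iminium ion formed from the 2-arylacrolein A8 and a chiral primary amine is attacked at its methylene by the carbon ortho to the hydroxyl of the symmetric phenol A7, enantioselective protonation of the enamine sets C3, and the phenol closes the lactol A6.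
- Merits: this is the shortest and most convergent road, and the symmetry of A7 removes any regiochemical question in the C–C bond formation.
- Weak points:
  - The stereocentre is set by protonation and then sits alpha to a latent aldehyde (ring–chain tautomerism of the lactol), so its integrity is least secure.
  - After the annulation O5 and O7 carry the same acetal. One must become a methyl ether and the other a free phenol, and acid-mediated acetal removal next to a prenyl group invites chroman formation. The symmetry that helps the key step becomes the problem after it.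
  - The lactol must be deoxygenated, again by silane/acid or by a reduction and re-closure detour.
  - O-alkylation of the phenol competes, and 2-arylacroleins polymerise.
- Comparison: if the O5/O7 differentiation were solved, this road would beat the chosen plan clearly in step count. The chosen plan sets against this that O5 and O7 are differentiated by construction, with one free and one silylated, and that C2 never needs adjustment.

Key step: step 13

Assumption: compounds 4, 7, 14 and 19 are bought; the titanium enolate of imide 6 is taken to react with the same facial sense as in the known alkylations and Michael additions of this auxiliary, so that the (R)-auxiliary gives the (R)-centre.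

## Route

Step 1
Reactants: 1 2,4-dihydroxyphenylacetic acid
Product: 3 2-[2,4-bis(triisopropylsilyloxy)phenyl]acetic acid, via tris-silylated silyl ester 2 (not isolated)
Conditions: TIPSCl (3.3 equiv), imidazole, DMF, rt; then K2CO3, MeOH–THF–H2O, 0 °C; acidify to pH 4
Reagents that add atoms: triisopropylsilyl chloride, CC(C)[Si](Cl)(C(C)C)C(C)C
Why: Exhaustive silylation followed by selective solvolysis of the silyl ester, which is far more labile than an aryl silyl ether because carboxylate leaves from silicon much more readily than phenoxide; standard protection of a hydroxy acid.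

Step 2
Reactants: 3 2-[2,4-bis(triisopropylsilyloxy)phenyl]acetic acid; 4 (4R)-4-benzyl-1,3-oxazolidin-2-one
Product: 6 (4R)-4-benzyl-3-{2-[2,4-bis(triisopropylsilyloxy)phenyl]acetyl}-1,3-oxazolidin-2-one, via mixed pivalic anhydride 5 (not isolated)
Conditions: t-BuCOCl, Et3N, THF, −20 °C; then LiCl, 4, −20 °C → rt
Reagents that add atoms: none
Why: N-Acylation of the oxazolidinone through the mixed pivalic anhydride under LiCl/amine activation; the hindered pivaloyl carbonyl steers attack to the arylacetyl carbon and no strong base touches the aryl silyl ethers.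

Step 3
Reactants: 6 (4R)-4-benzyl-3-{2-[2,4-bis(triisopropylsilyloxy)phenyl]acetyl}-1,3-oxazolidin-2-one; 7 tert-butyl acrylate
Product: 9 tert-butyl (4R)-5-[(4R)-4-benzyl-2-oxo-1,3-oxazolidin-3-yl]-4-[2,4-bis(triisopropylsilyloxy)phenyl]-5-oxopentanoate, via titanium enolate 8 (not isolated)
Conditions: TiCl3(Oi-Pr), i-Pr2NEt, CH2Cl2, 0 °C; then 7, 0 °C
Reagents that add atoms: none
Why: Auxiliary-controlled Michael addition of a chelated Z titanium enolate formed by soft enolisation; the benzyl group of the (R)-auxiliary shields one enolate face, the acrylate bonds on the opposite face, and the new centre (later C3) should be R. Aryl triisopropylsilyl ethers are inert to the mild titanium Lewis acid.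

Step 4
Reactants: 9 tert-butyl (4R)-5-[(4R)-4-benzyl-2-oxo-1,3-oxazolidin-3-yl]-4-[2,4-bis(triisopropylsilyloxy)phenyl]-5-oxopentanoate
Product: 11 (5R)-5-[2,4-bis(triisopropylsilyloxy)phenyl]oxan-2-one, via hydroxy ester 10 (not isolated)
Conditions: LiBH4, MeOH (1 equiv), THF, 0 °C; aqueous work-up; then TsOH·H2O (cat.), PhMe, 80 °C
Reagents that add atoms: none
Why: Reductive cleavage of the auxiliary: LiBH4 reduces the activated imide carbonyl in preference to the tert-butyl ester and returns 4; acid-catalysed lactonisation of the delta-hydroxy tert-butyl ester then closes the six-membered lactone. After the reduction the stereocentre is no longer alpha to a carbonyl and cannot epimerise.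

Step 5
Reactants: 11 (5R)-5-[2,4-bis(triisopropylsilyloxy)phenyl]oxan-2-one
Product: 13 (3R)-3-[2,4-bis(triisopropylsilyloxy)phenyl]-3,4-dihydro-2H-pyran-6-yl diphenyl phosphate, via potassium enolate 12 (not isolated)
Conditions: KN(SiMe3)2, (PhO)2P(O)Cl, THF–DMPU, −78 °C
Reagents that add atoms: diphenyl chlorophosphate, O=P(Cl)(Oc1ccccc1)Oc1ccccc1
Why: O-Phosphorylation of a lactone enolate gives the cyclic ketene acetal phosphate, a more robust cross-coupling partner than the corresponding triflate; C3 of the lactone is the only enolisable position.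

Step 6
Reactants: 13 (3R)-3-[2,4-bis(triisopropylsilyloxy)phenyl]-3,4-dihydro-2H-pyran-6-yl diphenyl phosphate; 14 tributyl(1-ethoxyvinyl)stannane
Product: 16 1-{(3R)-3-[2,4-bis(triisopropylsilyloxy)phenyl]-3,4-dihydro-2H-pyran-6-yl}ethan-1-one, via ethoxydiene 15 (not isolated)
Conditions: Pd(PPh3)4 (5 mol %), LiCl, THF, 65 °C; then 1 M HCl, THF, 0 °C
Reagents that add atoms: water, O
Why: Stille coupling of the ketene acetal phosphate with an acetyl anion equivalent, then mild hydrolysis of the acyclic enol ether of 15. Once the ketone exists the ring enol ether is deactivated, since its protonation would place a cation next to the carbonyl, and it should survive.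

Step 7
Reactants: 16 1-{(3R)-3-[2,4-bis(triisopropylsilyloxy)phenyl]-3,4-dihydro-2H-pyran-6-yl}ethan-1-one
Product: 17 1-[(3R)-3-(2,4-dihydroxyphenyl)-3,4-dihydro-2H-pyran-6-yl]ethan-1-one
Conditions: Bu4NF, AcOH, THF, 0 °C
Reagents that add atoms: none
Why: Fluoride cleavage of both aryl silyl ethers; acetic acid buffering keeps the liberated phenoxides from aldol or conjugate addition chemistry with the enone.

Step 8
Reactants: 17 1-[(3R)-3-(2,4-dihydroxyphenyl)-3,4-dihydro-2H-pyran-6-yl]ethan-1-one
Product: 18 1-{(3R)-3-[2-hydroxy-4-(triisopropylsilyloxy)phenyl]-3,4-dihydro-2H-pyran-6-yl}ethan-1-one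
Conditions: TIPSCl (1.05 equiv), imidazole, DMF, −20 → 0 °C
Reagents that add atoms: triisopropylsilyl chloride, CC(C)[Si](Cl)(C(C)C)C(C)C
Why: Regioselective kinetic silylation: the bulky silyl chloride should take the hydroxyl para to the ring C substituent, because the ortho hydroxyl is shielded by the adjacent secondary alkyl group.

Step 9
Reactants: 18 1-{(3R)-3-[2-hydroxy-4-(triisopropylsilyloxy)phenyl]-3,4-dihydro-2H-pyran-6-yl}ethan-1-one; 19 3-chloro-3-methylbut-1-yne
Product: 20 1-{(3R)-3-[2-(2-methylbut-3-yn-2-yloxy)-4-(triisopropylsilyloxy)phenyl]-3,4-dihydro-2H-pyran-6-yl}ethan-1-one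
Conditions: CuCl2·2H2O (1 mol %), DBU, MeCN, 0 °C
Reagents that add atoms: none
Why: Copper-catalysed O-propargylation of a phenol with a tertiary propargylic chloride, which proceeds through a copper allenylidene and so succeeds at a tertiary centre under mild base; only one free phenol is present.

Step 10
Reactants: 20 1-{(3R)-3-[2-(2-methylbut-3-yn-2-yloxy)-4-(triisopropylsilyloxy)phenyl]-3,4-dihydro-2H-pyran-6-yl}ethan-1-one
Product: 23 2-diazo-1-{(3R)-3-[2-(2-methylbut-3-yn-2-yloxy)-4-(triisopropylsilyloxy)phenyl]-3,4-dihydro-2H-pyran-6-yl}ethan-1-one, via lithium enolate 21 (not isolated), via trifluoroacetyl diketone 22 (not isolated)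
Conditions: LiN(SiMe3)2 (1.1 equiv), THF, −78 °C; CF3CO2CH2CF3, −78 °C; then MsN3, Et3N, H2O, MeCN, rt
Reagents that add atoms: methanesulfonyl azide, CS(=O)(=O)N=[N+]=[N-]
Why: Detrifluoroacetylative diazo transfer: the kinetic methyl enolate 21 is trifluoroacetylated to 22, which accepts the diazo group from the sulfonyl azide and loses the trifluoroacetyl group as its sulfonamide. The methyl ketone is several pK units more acidic than the acetylenic C–H, and this is the standard entry to unsaturated diazo ketones, where acid chloride and diazomethane give pyrazolines.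

Step 11
Reactants: 24 4-methylpent-3-enoic acid
Product: 25 methyl 4-methylpent-3-enoate
Conditions: MeI, K2CO3, DMF, rt
Reagents that add atoms: iodomethane, CI
Why: Carboxylate O-alkylation under non-acidic conditions; acid-catalysed esterification is avoided because the trisubstituted alkene would lactonise onto the acid.

Step 12
Reactants: 25 methyl 4-methylpent-3-enoate
Product: 28 triisopropyl[(5-methylhex-4-en-1-yn-1-yl)oxy]silane, via dibromo enolate 26 (not isolated), via lithium ynolate 27 (not isolated)
Conditions: CH2Br2, lithium 2,2,6,6-tetramethylpiperidide (2 equiv), THF, −78 °C; 25; then n-BuLi, −78 → 0 °C; then TIPSCl, −78 °C → rt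
Reagents that add atoms: dibromomethane, BrCBr; triisopropylsilyl chloride, CC(C)[Si](Cl)(C(C)C)C(C)C
Why: Kowalski ester homologation stopped at the ynolate: dibromomethyllithium adds to the ester to give enolate 26, bromine–lithium exchange and 1,2-shift give ynolate 27, and the bulky silyl chloride traps it on oxygen.

Step 13
Reactants: 23 2-diazo-1-{(3R)-3-[2-(2-methylbut-3-yn-2-yloxy)-4-(triisopropylsilyloxy)phenyl]-3,4-dihydro-2H-pyran-6-yl}ethan-1-one; 28 triisopropyl[(5-methylhex-4-en-1-yn-1-yl)oxy]silane
Product: 33 (3R)-3-[2-(2-methylbut-3-yn-2-yloxy)-4-(triisopropylsilyloxy)phenyl]-6-(3-methylbut-2-en-1-yl)-7-(triisopropylsilyloxy)-3,4-dihydro-2H-chromen-5-ol, via vinylketene 29 (not isolated), via cyclobutenone 30 (not isolated), via dienylketene 31 (not isolated), via cyclohexadienone 32 (not isolated)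
Conditions: hν (medium-pressure mercury lamp, Pyrex filter, above 300 nm), 28 (1.5 equiv), degassed ClCH2CH2Cl, rt; then 80 °C
Reagents that add atoms: none
Why: Light above 300 nm is absorbed by the diazo ketone alone and expels N2; Wolff rearrangement with 1,2-shift of the dihydropyranyl carbon forms C8–C8a and gives vinylketene 29, in which C8a already carries O1. The nucleophilic, prenyl-bearing carbon of siloxyalkyne 28 attacks the ketene carbon in a regiospecific [2+2] cycloaddition (C5–C6 and C7–C8), giving cyclobutenone 30. Four-electron electrocyclic opening of 30 (by light or at 80 °C) gives dienylketene 31, whose six-electron disrotatory electrocyclisation joins the ketene carbon to C4a (C4a–C5) and closes ring A as dienone 32, which tautomerises to phenol 33. The closest known reaction type is the Danheiser benzannulation in its diazo ketone form with siloxyalkynes, established for diazo ketones of 1-acylcycloalkenes, of which 23 is the 2-oxa analogue. No stereocentre is created, since the sp3 centres of 30 and 32 vanish on aromatisation, and C3 is remote and not enolisable. The step needs regiocontrol, secured by the polarity of ketene and ynol ether (the bulky silyl group also blocks silyl migration to carbon), and capture of 29 by 28 in preference to the tethered terminal alkyne, secured by the far higher nucleophilicity of the ynol ether. A 1,5-hydrogen shift of 29 is excluded because the ring methylene is trans to the ketene across the ring double bond, and 80 °C is below the onset of the propargyl ether rearrangement.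

Step 14
Reactants: 33 (3R)-3-[2-(2-methylbut-3-yn-2-yloxy)-4-(triisopropylsilyloxy)phenyl]-6-(3-methylbut-2-en-1-yl)-7-(triisopropylsilyloxy)-3,4-dihydro-2H-chromen-5-ol
Product: 34 (3R)-5-methoxy-3-[2-(2-methylbut-3-yn-2-yloxy)-4-(triisopropylsilyloxy)phenyl]-6-(3-methylbut-2-en-1-yl)-7-(triisopropylsilyloxy)-3,4-dihydro-2H-chromene
Conditions: MeI, K2CO3, acetone, 50 °C
Reagents that add atoms: iodomethane, CI
Why: Williamson methylation of the only free phenol; aryl triisopropylsilyl ethers and the terminal alkyne tolerate carbonate in acetone. Methylating before the thermal step means no free ortho-prenylphenol is heated.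

Step 15
Reactants: 34 (3R)-5-methoxy-3-[2-(2-methylbut-3-yn-2-yloxy)-4-(triisopropylsilyloxy)phenyl]-6-(3-methylbut-2-en-1-yl)-7-(triisopropylsilyloxy)-3,4-dihydro-2H-chromene
Product: 38 (3R)-3-[2,2-dimethyl-5-(triisopropylsilyloxy)-2H-chromen-8-yl]-5-methoxy-6-(3-methylbut-2-en-1-yl)-7-(triisopropylsilyloxy)-3,4-dihydro-2H-chromene, via allenyl dienone 35 (not isolated), via allenylphenol 36 (not isolated), via quinone methide 37 (not isolated)
Conditions: PhNEt2, 190 °C
Reagents that add atoms: none
Why: Aryl propargyl ether Claisen rearrangement: the [3,3] shift can only reach C3', since C1' is substituted, giving allenyl dienone 35; tautomerisation to 36, a 1,5-hydrogen shift to quinone methide 37 and oxa-six-electron electrocyclisation close the 2,2-dimethylchromene on O2'.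

Step 16
Reactants: 38 (3R)-3-[2,2-dimethyl-5-(triisopropylsilyloxy)-2H-chromen-8-yl]-5-methoxy-6-(3-methylbut-2-en-1-yl)-7-(triisopropylsilyloxy)-3,4-dihydro-2H-chromene
Product: 39 (3R)-3-(5-hydroxy-2,2-dimethyl-2H-chromen-8-yl)-5-methoxy-6-(3-methylbut-2-en-1-yl)-3,4-dihydro-2H-chromen-7-ol
Conditions: Bu4NF, AcOH, THF, 0 °C → rt
Reagents that add atoms: none
Why: Fluoride cleavage of the two aryl silyl ethers under buffered conditions that leave the prenyl group, the chromene and the stereocentre untouched.

## Compound list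

1 | 2,4-dihydroxyphenylacetic acid | OC(=O)Cc1ccc(O)cc1O | starting material
2 | triisopropylsilyl 2-[2,4-bis(triisopropylsilyloxy)phenyl]acetate | CC(C)[Si](OC(=O)Cc1ccc(O[Si](C(C)C)(C(C)C)C(C)C)cc1O[Si](C(C)C)(C(C)C)C(C)C)(C(C)C)C(C)C | intermediate
3 | 2-[2,4-bis(triisopropylsilyloxy)phenyl]acetic acid | OC(=O)Cc1ccc(O[Si](C(C)C)(C(C)C)C(C)C)cc1O[Si](C(C)C)(C(C)C)C(C)C | intermediate
4 | (4R)-4-benzyl-1,3-oxazolidin-2-one | O=C1N[C@H](Cc2ccccc2)CO1 | starting material
5 | 2-[2,4-bis(triisopropylsilyloxy)phenyl]acetic pivalic anhydride | CC(C)(C)C(=O)OC(=O)Cc1ccc(O[Si](C(C)C)(C(C)C)C(C)C)cc1O[Si](C(C)C)(C(C)C)C(C)C | intermediate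
6 | (4R)-4-benzyl-3-{2-[2,4-bis(triisopropylsilyloxy)phenyl]acetyl}-1,3-oxazolidin-2-one | O=C(Cc1ccc(O[Si](C(C)C)(C(C)C)C(C)C)cc1O[Si](C(C)C)(C(C)C)C(C)C)N1[C@H](Cc2ccccc2)COC1=O | intermediate
7 | tert-butyl acrylate | C=CC(=O)OC(C)(C)C | starting material
8 | (Z)-dichloro(isopropoxy)titanium enolate of 6 | CC(C)O[Ti](Cl)(Cl)O/C(=C\c1ccc(O[Si](C(C)C)(C(C)C)C(C)C)cc1O[Si](C(C)C)(C(C)C)C(C)C)N1[C@H](Cc2ccccc2)COC1=O | intermediate
9 | tert-butyl (4R)-5-[(4R)-4-benzyl-2-oxo-1,3-oxazolidin-3-yl]-4-[2,4-bis(triisopropylsilyloxy)phenyl]-5-oxopentanoate | CC(C)(C)OC(=O)CC[C@H](c1ccc(O[Si](C(C)C)(C(C)C)C(C)C)cc1O[Si](C(C)C)(C(C)C)C(C)C)C(=O)N1[C@H](Cc2ccccc2)COC1=O | intermediate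
10 | tert-butyl (4R)-4-[2,4-bis(triisopropylsilyloxy)phenyl]-5-hydroxypentanoate | CC(C)(C)OC(=O)CC[C@H](c1ccc(O[Si](C(C)C)(C(C)C)C(C)C)cc1O[Si](C(C)C)(C(C)C)C(C)C)CO | intermediate
11 | (5R)-5-[2,4-bis(triisopropylsilyloxy)phenyl]oxan-2-one | O=C1CC[C@H](c2ccc(O[Si](C(C)C)(C(C)C)C(C)C)cc2O[Si](C(C)C)(C(C)C)C(C)C)CO1 | intermediate
12 | potassium (3R)-3-[2,4-bis(triisopropylsilyloxy)phenyl]-3,4-dihydro-2H-pyran-6-olate (enolate of 11) | [K+].[O-]C1=CC[C@H](c2ccc(O[Si](C(C)C)(C(C)C)C(C)C)cc2O[Si](C(C)C)(C(C)C)C(C)C)CO1 | intermediate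
13 | (3R)-3-[2,4-bis(triisopropylsilyloxy)phenyl]-3,4-dihydro-2H-pyran-6-yl diphenyl phosphate | O=P(Oc1ccccc1)(Oc1ccccc1)OC1=CC[C@H](c2ccc(O[Si](C(C)C)(C(C)C)C(C)C)cc2O[Si](C(C)C)(C(C)C)C(C)C)CO1 | intermediate
14 | tributyl(1-ethoxyvinyl)stannane | CCCC[Sn](CCCC)(CCCC)C(=C)OCC | starting material
15 | (3R)-3-[2,4-bis(triisopropylsilyloxy)phenyl]-6-(1-ethoxyvinyl)-3,4-dihydro-2H-pyran | CCOC(=C)C1=CC[C@H](c2ccc(O[Si](C(C)C)(C(C)C)C(C)C)cc2O[Si](C(C)C)(C(C)C)C(C)C)CO1 | intermediate
16 | 1-{(3R)-3-[2,4-bis(triisopropylsilyloxy)phenyl]-3,4-dihydro-2H-pyran-6-yl}ethan-1-one | CC(=O)C1=CC[C@H](c2ccc(O[Si](C(C)C)(C(C)C)C(C)C)cc2O[Si](C(C)C)(C(C)C)C(C)C)CO1 | intermediate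
17 | 1-[(3R)-3-(2,4-dihydroxyphenyl)-3,4-dihydro-2H-pyran-6-yl]ethan-1-one | CC(=O)C1=CC[C@H](c2ccc(O)cc2O)CO1 | intermediate
18 | 1-{(3R)-3-[2-hydroxy-4-(triisopropylsilyloxy)phenyl]-3,4-dihydro-2H-pyran-6-yl}ethan-1-one | CC(=O)C1=CC[C@H](c2ccc(O[Si](C(C)C)(C(C)C)C(C)C)cc2O)CO1 | intermediate
19 | 3-chloro-3-methylbut-1-yne | CC(C)(Cl)C#C | starting material
20 | 1-{(3R)-3-[2-(2-methylbut-3-yn-2-yloxy)-4-(triisopropylsilyloxy)phenyl]-3,4-dihydro-2H-pyran-6-yl}ethan-1-one | CC(=O)C1=CC[C@H](c2ccc(O[Si](C(C)C)(C(C)C)C(C)C)cc2OC(C)(C)C#C)CO1 | intermediate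
21 | lithium enolate of 20 (methyl side) | [Li+].[O-]C(=C)C1=CC[C@H](c2ccc(O[Si](C(C)C)(C(C)C)C(C)C)cc2OC(C)(C)C#C)CO1 | intermediate
22 | 4,4,4-trifluoro-1-{(3R)-3-[2-(2-methylbut-3-yn-2-yloxy)-4-(triisopropylsilyloxy)phenyl]-3,4-dihydro-2H-pyran-6-yl}butane-1,3-dione | O=C(CC(=O)C(F)(F)F)C1=CC[C@H](c2ccc(O[Si](C(C)C)(C(C)C)C(C)C)cc2OC(C)(C)C#C)CO1 | intermediate
23 | 2-diazo-1-{(3R)-3-[2-(2-methylbut-3-yn-2-yloxy)-4-(triisopropylsilyloxy)phenyl]-3,4-dihydro-2H-pyran-6-yl}ethan-1-one | [N-]=[N+]=CC(=O)C1=CC[C@H](c2ccc(O[Si](C(C)C)(C(C)C)C(C)C)cc2OC(C)(C)C#C)CO1 | intermediate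
24 | 4-methylpent-3-enoic acid | CC(C)=CCC(=O)O | starting material
25 | methyl 4-methylpent-3-enoate | CC(C)=CCC(=O)OC | intermediate
26 | lithium 1,1-dibromo-5-methylhexa-1,4-dien-2-olate | [Li+].[O-]C(CC=C(C)C)=C(Br)Br | intermediate
27 | lithium 5-methylhex-4-en-1-yn-1-olate | [Li+].[O-]C#CCC=C(C)C | intermediate
28 | triisopropyl[(5-methylhex-4-en-1-yn-1-yl)oxy]silane | CC(C)=CCC#CO[Si](C(C)C)(C(C)C)C(C)C | intermediate
29 | 2-{(3R)-3-[2-(2-methylbut-3-yn-2-yloxy)-4-(triisopropylsilyloxy)phenyl]-3,4-dihydro-2H-pyran-6-yl}ethenone (vinylketene) | O=C=CC1=CC[C@H](c2ccc(O[Si](C(C)C)(C(C)C)C(C)C)cc2OC(C)(C)C#C)CO1 | intermediate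
30 | 4-{(3R)-3-aryl-3,4-dihydro-2H-pyran-6-yl}-2-(3-methylbut-2-en-1-yl)-3-(triisopropylsilyloxy)cyclobut-2-en-1-one, aryl as in 23, both epimers at the ring carbon | O=C1C(CC=C(C)C)=C(O[Si](C(C)C)(C(C)C)C(C)C)C1C1=CC[C@H](c2ccc(O[Si](C(C)C)(C(C)C)C(C)C)cc2OC(C)(C)C#C)CO1 | intermediate
31 | (3E)-4-{(3R)-3-aryl-3,4-dihydro-2H-pyran-6-yl}-2-(3-methylbut-2-en-1-yl)-3-(triisopropylsilyloxy)buta-1,3-dien-1-one, aryl as in 23 (dienylketene) | O=C=C(CC=C(C)C)/C(O[Si](C(C)C)(C(C)C)C(C)C)=C\C1=CC[C@H](c2ccc(O[Si](C(C)C)(C(C)C)C(C)C)cc2OC(C)(C)C#C)CO1 | intermediate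
32 | 4a-H keto tautomer of 33 (3,4-dihydro-2H-chromen-5(4aH)-one, both epimers at C4a) | O=C1C(CC=C(C)C)=C(O[Si](C(C)C)(C(C)C)C(C)C)C=C2OC[C@@H](c3ccc(O[Si](C(C)C)(C(C)C)C(C)C)cc3OC(C)(C)C#C)CC12 | intermediate
33 | (3R)-3-[2-(2-methylbut-3-yn-2-yloxy)-4-(triisopropylsilyloxy)phenyl]-6-(3-methylbut-2-en-1-yl)-7-(triisopropylsilyloxy)-3,4-dihydro-2H-chromen-5-ol | Oc1c(CC=C(C)C)c(O[Si](C(C)C)(C(C)C)C(C)C)cc2c1C[C@H](c1ccc(O[Si](C(C)C)(C(C)C)C(C)C)cc1OC(C)(C)C#C)CO2 | intermediate
34 | (3R)-5-methoxy-3-[2-(2-methylbut-3-yn-2-yloxy)-4-(triisopropylsilyloxy)phenyl]-6-(3-methylbut-2-en-1-yl)-7-(triisopropylsilyloxy)-3,4-dihydro-2H-chromene | COc1c(CC=C(C)C)c(O[Si](C(C)C)(C(C)C)C(C)C)cc2c1C[C@H](c1ccc(O[Si](C(C)C)(C(C)C)C(C)C)cc1OC(C)(C)C#C)CO2 | intermediate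
35 | 6-(chroman-3-yl)-2-(3-methylbuta-1,2-dien-1-yl)-3-(triisopropylsilyloxy)cyclohexa-3,5-dien-1-one, chroman as in 34 (allenyl dienone) | COc1c(CC=C(C)C)c(O[Si](C(C)C)(C(C)C)C(C)C)cc2c1C[C@H](C1=CC=C(O[Si](C(C)C)(C(C)C)C(C)C)C(C=C=C(C)C)C1=O)CO2 | intermediate
36 | 6-(chroman-3-yl)-2-(3-methylbuta-1,2-dien-1-yl)-3-(triisopropylsilyloxy)phenol, chroman as in 34 | COc1c(CC=C(C)C)c(O[Si](C(C)C)(C(C)C)C(C)C)cc2c1C[C@H](c1ccc(O[Si](C(C)C)(C(C)C)C(C)C)c(C=C=C(C)C)c1O)CO2 | intermediate
37 | 2-(chroman-3-yl)-6-(3-methylbut-2-en-1-ylidene)-5-(triisopropylsilyloxy)cyclohexa-2,4-dien-1-one, chroman as in 34 (ortho-quinone methide) | COc1c(CC=C(C)C)c(O[Si](C(C)C)(C(C)C)C(C)C)cc2c1C[C@H](C1=CC=C(O[Si](C(C)C)(C(C)C)C(C)C)C(=CC=C(C)C)C1=O)CO2 | intermediate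
38 | (3R)-3-[2,2-dimethyl-5-(triisopropylsilyloxy)-2H-chromen-8-yl]-5-methoxy-6-(3-methylbut-2-en-1-yl)-7-(triisopropylsilyloxy)-3,4-dihydro-2H-chromene | COc1c(CC=C(C)C)c(O[Si](C(C)C)(C(C)C)C(C)C)cc2c1C[C@H](c1ccc(O[Si](C(C)C)(C(C)C)C(C)C)c3c1OC(C)(C)C=C3)CO2 | intermediate
39 | (3R)-3-(5-hydroxy-2,2-dimethyl-2H-chromen-8-yl)-5-methoxy-6-(3-methylbut-2-en-1-yl)-3,4-dihydro-2H-chromen-7-ol | COc1c(CC=C(C)C)c(O)cc2c1C[C@H](c1ccc(O)c3c1OC(C)(C)C=C3)CO2 | target

## Step count and least certain steps

Total: 16 steps. Longest linear sequence: 14 steps (steps 1–10 and 13–16); steps 11 and 12 make the siloxyalkyne.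

**Step 13 (key step).** Most likely to go wrong is capture of the vinylketene: competing photoreaction or premature thermal rearrangement of the aryl dimethylpropargyl ether, addition of the carbene or ketene to the tethered terminal alkyne, and ketene dimerisation when the [2+2] step is slow. The fallback keeps the annulation but takes the propargyl ether out of it. Phenol 18 is O-allylated (allyl bromide, K2CO3, acetone) to the allyl ether ketone F1. F1 is converted as in step 10 into the diazo ketone F2. F2 is irradiated with 28 to give the annulated phenol F3, which is methylated to F4. The allyl group is removed with Pd(PPh3)4 and morpholine to give the 2'-phenol F5, and copper-catalysed propargylation of F5 with 19 returns to the route at 34.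

**Step 12.** The ester has doubly activated alpha-hydrogens (allylic and next to the carbonyl). Enolisation by the carbenoid or the amide base, with drift of the double bond into conjugation, can outrun carbonyl addition, and C-silylation of the ynolate would give a silylketene. The fallback makes the ynolate by oxidation of an acetylide instead. From 25, reduction with i-Bu2AlH at −78 °C gives 4-methylpent-3-enal F6. Corey–Fuchs olefination (CBr4, PPh3, Et3N) gives the dibromoalkene F7. n-BuLi (2 equiv) gives the lithium acetylide F8, which is oxidised in the same flask with LiOOt-Bu to ynolate 27 and silylated (TIPSOTf) to rejoin at 28.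

**Step 6.** The ketene acetal phosphate can hydrolyse back to the lactone before oxidative addition, and the acid treatment can over-hydrolyse the ring enol ether before the deactivating ketone has formed. The fallback inserts carbon monoxide instead of using tin and acid. Phosphate 13 is methoxycarbonylated (CO, MeOH, Et3N, Pd(PPh3)4) to the methyl dihydropyrancarboxylate F9. F9 is converted with MeNHOMe·HCl and i-PrMgCl into the Weinreb amide F10, and MeMgBr gives ketone 16.

**Step 8.** Silylation at the hindered O2' hydroxyl and double silylation can compete if the steric bias of the ring C substituent is smaller than expected. The fallback exerts the discrimination in a cleavage step instead. Diol 17 is acetylated (Ac2O, pyridine) to the diacetate F11. The exposed 4'-acetate is removed selectively (Candida antarctica lipase B with n-butanol, or one equivalent of an amine) to give the 2'-acetate 4'-phenol F12. F12 is silylated without ambiguity to the 2'-acetate 4'-silyl ether F13, and brief K2CO3/MeOH at 0 °C removes the acetate to give 18.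

**Step 3.** The bulky ortho silyloxy group may slow the Michael addition so that acrylate oligomerisation or loss of facial selectivity intervenes, and the acidic alpha-aryl centre of the adduct may epimerise before work-up. The fallback forms the same bond by alkylation and builds the lactone by oxidation. Imide 6 is allylated (NaN(SiMe3)2, allyl iodide, −78 °C; same facial sense) to the pentenoyl imide F14. LiBH4 gives the pentenol F15. Hydroboration with 9-BBN and oxidation with NaBO3·4H2O gives the 1,5-diol F16. TEMPO/PhI(OAc)2 oxidises the unhindered primary alcohol and closes the lactol, which is oxidised on to lactone 11.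

## Further compounds

F1 | step 13 | 1-{(3R)-3-[2-(allyloxy)-4-(triisopropylsilyloxy)phenyl]-3,4-dihydro-2H-pyran-6-yl}ethan-1-one | CC(=O)C1=CC[C@H](c2ccc(O[Si](C(C)C)(C(C)C)C(C)C)cc2OCC=C)CO1
F2 | step 13 | 1-{(3R)-3-[2-(allyloxy)-4-(triisopropylsilyloxy)phenyl]-3,4-dihydro-2H-pyran-6-yl}-2-diazoethan-1-one | [N-]=[N+]=CC(=O)C1=CC[C@H](c2ccc(O[Si](C(C)C)(C(C)C)C(C)C)cc2OCC=C)CO1
F3 | step 13 | (3R)-3-[2-(allyloxy)-4-(triisopropylsilyloxy)phenyl]-6-(3-methylbut-2-en-1-yl)-7-(triisopropylsilyloxy)-3,4-dihydro-2H-chromen-5-ol | Oc1c(CC=C(C)C)c(O[Si](C(C)C)(C(C)C)C(C)C)cc2c1C[C@H](c1ccc(O[Si](C(C)C)(C(C)C)C(C)C)cc1OCC=C)CO2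
F4 | step 13 | (3R)-3-[2-(allyloxy)-4-(triisopropylsilyloxy)phenyl]-5-methoxy-6-(3-methylbut-2-en-1-yl)-7-(triisopropylsilyloxy)-3,4-dihydro-2H-chromene | COc1c(CC=C(C)C)c(O[Si](C(C)C)(C(C)C)C(C)C)cc2c1C[C@H](c1ccc(O[Si](C(C)C)(C(C)C)C(C)C)cc1OCC=C)CO2
F5 | step 13 | 2-[(3R)-5-methoxy-6-(3-methylbut-2-en-1-yl)-7-(triisopropylsilyloxy)-3,4-dihydro-2H-chromen-3-yl]-5-(triisopropylsilyloxy)phenol | COc1c(CC=C(C)C)c(O[Si](C(C)C)(C(C)C)C(C)C)cc2c1C[C@H](c1ccc(O[Si](C(C)C)(C(C)C)C(C)C)cc1O)CO2
F6 | step 12 | 4-methylpent-3-enal | CC(C)=CCC=O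
F7 | step 12 | 1,1-dibromo-5-methylhexa-1,4-diene | CC(C)=CCC=C(Br)Br
F8 | step 12 | lithium 5-methylhex-4-en-1-yn-1-ide | [Li+].[C-]#CCC=C(C)C
F9 | step 6 | methyl (3R)-3-[2,4-bis(triisopropylsilyloxy)phenyl]-3,4-dihydro-2H-pyran-6-carboxylate | COC(=O)C1=CC[C@H](c2ccc(O[Si](C(C)C)(C(C)C)C(C)C)cc2O[Si](C(C)C)(C(C)C)C(C)C)CO1
F10 | step 6 | (3R)-3-[2,4-bis(triisopropylsilyloxy)phenyl]-N-methoxy-N-methyl-3,4-dihydro-2H-pyran-6-carboxamide | CON(C)C(=O)C1=CC[C@H](c2ccc(O[Si](C(C)C)(C(C)C)C(C)C)cc2O[Si](C(C)C)(C(C)C)C(C)C)CO1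
F11 | step 8 | 4-[(3R)-6-acetyl-3,4-dihydro-2H-pyran-3-yl]-1,3-phenylene diacetate | CC(=O)C1=CC[C@H](c2ccc(OC(C)=O)cc2OC(C)=O)CO1
F12 | step 8 | 2-[(3R)-6-acetyl-3,4-dihydro-2H-pyran-3-yl]-5-hydroxyphenyl acetate | CC(=O)C1=CC[C@H](c2ccc(O)cc2OC(C)=O)CO1
F13 | step 8 | 2-[(3R)-6-acetyl-3,4-dihydro-2H-pyran-3-yl]-5-(triisopropylsilyloxy)phenyl acetate | CC(=O)C1=CC[C@H](c2ccc(O[Si](C(C)C)(C(C)C)C(C)C)cc2OC(C)=O)CO1
F14 | step 3 | (4R)-4-benzyl-3-{(2R)-2-[2,4-bis(triisopropylsilyloxy)phenyl]pent-4-enoyl}-1,3-oxazolidin-2-one | C=CC[C@H](c1ccc(O[Si](C(C)C)(C(C)C)C(C)C)cc1O[Si](C(C)C)(C(C)C)C(C)C)C(=O)N1[C@H](Cc2ccccc2)COC1=O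
F15 | step 3 | (2R)-2-[2,4-bis(triisopropylsilyloxy)phenyl]pent-4-en-1-ol | C=CC[C@H](c1ccc(O[Si](C(C)C)(C(C)C)C(C)C)cc1O[Si](C(C)C)(C(C)C)C(C)C)CO
F16 | step 3 | (2R)-2-[2,4-bis(triisopropylsilyloxy)phenyl]pentane-1,5-diol | OCCC[C@H](c1ccc(O[Si](C(C)C)(C(C)C)C(C)C)cc1O[Si](C(C)C)(C(C)C)C(C)C)CO
A1 | alternative 1 | (3R)-5-methoxy-7-(methoxymethoxy)-3-[5-(methoxymethoxy)-2,2-dimethyl-2H-chromen-8-yl]-6-(3-methylbut-2-en-1-yl)chroman-2-one | COc1c(CC=C(C)C)c(OCOC)cc2c1C[C@H](c1ccc(OCOC)c3c1OC(C)(C)C=C3)C(=O)O2
A2 | alternative 1 | 5-methoxy-3-(methoxymethoxy)-4-(3-methylbut-2-en-1-yl)-6-methylidenecyclohexa-2,4-dien-1-one (ortho-quinone methide) | C=C1C(=O)C=C(OCOC)C(CC=C(C)C)=C1OC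
A3 | alternative 1 | 4-nitrophenyl 2-[5-(methoxymethoxy)-2,2-dimethyl-2H-chromen-8-yl]acetate | O=C(Cc1ccc(OCOC)c2C=CC(C)(C)Oc12)Oc1ccc([N+](=O)[O-])cc1
A4 | alternative 2 | 4-[(3R)-5-methoxy-7-(methoxymethoxy)-6-(3-methylbut-2-en-1-yl)-3,4-dihydro-2H-chromen-3-yl]cyclohexane-1,3-dione, epimers at the dione ring carbon | COc1c(CC=C(C)C)c(OCOC)cc2c1C[C@H](C1CCC(=O)CC1=O)CO2
A5 | alternative 2 | 1-[(3R)-5-methoxy-7-(methoxymethoxy)-6-(3-methylbut-2-en-1-yl)-3,4-dihydro-2H-chromen-3-yl]propan-2-one | COc1c(CC=C(C)C)c(OCOC)cc2c1C[C@H](CC(C)=O)CO2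
A6 | alternative 3 | (3R)-3-[2,2-dimethyl-5-(triisopropylsilyloxy)-2H-chromen-8-yl]-5,7-bis(methoxymethoxy)-6-(3-methylbut-2-en-1-yl)chroman-2-ol, mixture of anomers | OC1Oc2cc(OCOC)c(CC=C(C)C)c(OCOC)c2C[C@@H]1c1ccc(O[Si](C(C)C)(C(C)C)C(C)C)c2c1OC(C)(C)C=C2
A7 | alternative 3 | 3,5-bis(methoxymethoxy)-4-(3-methylbut-2-en-1-yl)phenol | COCOc1cc(O)cc(OCOC)c1CC=C(C)C
A8 | alternative 3 | 2-[2,2-dimethyl-5-(triisopropylsilyloxy)-2H-chromen-8-yl]prop-2-enal | C=C(C=O)c1ccc(O[Si](C(C)C)(C(C)C)C(C)C)c2C=CC(C)(C)Oc12
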